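**Retrosynthetic overview**
1. Numbering (guaiane type): ring C1 (C–OH, acyl), C5 (CH–O-isovaleryl), C6 (lactone CH–O), C7, C8, C9 (CHOH), C10 (CHMe); chain C2(=O)–C3=C4; lactone C11(=C13H2)–C12. The (Z)-enone is cut at C2–C3 (alkenylchromium + aldehyde, oxidation last).
2. The lactone C6–O bond is cut with inversion at C6: the C9 oxygen once bridged C6 and C9 in an 8-oxabicyclo[3.2.1]octane, and an acrylic acid arm on C7 displaces it, which also frees the C9 hydroxyl.
3. On that rigid bicycle C1 is a ketone; the C2 carbon, the C5 hydroxyl and H7 all enter from the exo face.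
4. The bicycle comes from a (4+3) cycloaddition of a chiral alkoxy-substituted 2-silyloxyallyl cation (C5–C1–C10) with tert-butyl furan-3-ylacetate (C6–C7–C8–C9 plus C11, C12). It forms C5–C6 and C9–C10 and closes the seven-membered carbocycle first (step 5); the lactone ring follows in step 13.
5. Enabling feature: in the cycloheptane, C6 and C9 both carry oxygen and stand 1,4 across the C7–C8 edge (a furan once C6 is inverted), while C1, oxygenated and flanked by C5 and C10, is the central carbon of an oxyallyl unit.

Key step: step 5

Remark 1: the target numbering is used for every intermediate; the target is (1S,5S,6R,7S,9R,10S). "Syn" and "anti" refer to the oxygen bridge C6–O–C9; "exo" is the face of that bridge.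
Remark 2 (assumption): the (1R)-1-phenylethoxy group is taken to expose the face of the cation that leads to the enantiomer drawn; if the sense is the opposite, (S)-1-phenylethanol is used and nothing else changes.

**Route**

Step 1
Reactants: 1 3-bromofuran; 2 (2-tert-butoxy-2-oxoethyl)zinc bromide
Product: 3 tert-butyl 2-(furan-3-yl)acetate
Conditions: Pd2(dba)3 (1 mol %), P(t-Bu)3 (2 mol %), THF, rt
Reagents that add atoms: none
Why: Negishi-type coupling of a Reformatsky zinc enolate with a heteroaryl bromide (oxidative addition to zerovalent palladium, transmetalation, reductive elimination) should give the ester directly; no stereocenter is formed.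

Step 2
Reactants: 4 2,2-diethoxy-N,N-dimethylacetamide
Product: 5 1,1-diethoxybutan-2-one
Conditions: EtMgBr (1.1 equiv), THF, −20 → 0 °C; aq. NH4Cl
Reagents that add atoms: ethylmagnesium bromide, CC[Mg]Br
Why: Grignard acyl substitution on a tertiary α,α-dialkoxy amide, in which the chelated tetrahedral magnesium adduct should persist until work-up and so stop at the ketone; no stereocenter.

Step 3
Reactants: 5 1,1-diethoxybutan-2-one; 6 (R)-1-phenylethanol
Product: 7 1-ethoxy-1-[(1R)-1-phenylethoxy]butan-2-one
Conditions: TsOH (2 mol %), toluene, 45 °C, reduced pressure (EtOH removed)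
Reagents that add atoms: none
Why: Acid-catalysed transacetalisation through the oxocarbenium ion should exchange one ethoxy group; the acetal carbon forms as both epimers, which is harmless because it becomes trigonal in step 5, and the carbinol centre of 6 is not touched.

Step 4
Reactants: 7 mixed acetal
Product: 8 (Z)-triethylsilyl enol ether of 7
Conditions: Et3SiCl, LiN(iPr)2, THF–DMPU, −78 °C
Reagents that add atoms: chlorotriethylsilane, CC[Si](Cl)(CC)CC
Why: Kinetic enolisation of the ethyl group with in situ O-silylation (the acetal C–H is hindered and deactivated by the alkoxy lone pairs); DMPU should favour the (Z)-enol ether with methyl cis to the silyloxy group.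

Step 5
Reactants: 8 (Z)-silyl enol ether acetal; 3 tert-butyl 2-(furan-3-yl)acetate
Product: 10 oxygen-bridged cycloadduct (8-oxabicyclo[3.2.1]oct-6-en-3-one), via oxyallyl cation triflate 9 (not isolated)
Conditions: 3 (1.5 equiv), Me3SiOTf (0.1 equiv), CH2Cl2, −95 → −78 °C; aq. NaHCO3
Reagents that add atoms: none
Why: Me3SiOTf silylates the ethoxy group of 8 and ionises the acetal to the alkoxy-stabilised 2-silyloxyallyl cation 9, whose C5–C1–C10 π-system (two electrons) adds across the furan diene (four electrons) in a compact, concerted but asynchronous (4+3) transition state; loss of the silyl group from the resulting silyloxocarbenium ion gives the ketone and returns the silyl triflate. The closest known reactions are the Lewis-acid-promoted (4+3) cycloadditions of acetal-derived alkoxy-substituted silyloxyallyl cations with furans, including those that carry a chiral 1-phenylethoxy group. One ring is closed, the cycloheptene (as the 8-oxabicyclo[3.2.1]oct-6-ene), by intermolecular suprafacial bonding of both cation termini to the two furan α-carbons, which forms C5–C6 and C10–C9. C6 and C9 are set cis by the furan; the C10 methyl and the C5 alkoxy group should end up equatorial (anti to the bridge) because the (Z)-configured, W-shaped cation reacts through the compact arrangement; the absolute sense comes from the 1-phenylethoxy group, whose phenyl ring covers one face of the cation. The step needs regioselectivity and facial selectivity: the oxocarbenium-like C5, where bonding is most advanced, should pair with the more nucleophilic furan α-carbon next to the side chain (future C6) and the more hindered methyl-bearing C10 with the free α-carbon (future C9), and the auxiliary at −95 °C should secure the face.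

Step 6
Reactants: 10 cycloadduct
Product: 11 bicyclic enone-free ketone with C5 = CH2
Conditions: SmI2 (2.5 equiv), THF–MeOH, −78 °C
Reagents that add atoms: none
Why: Reductive cleavage of the α-alkoxy ketone by divalent samarium (two single-electron transfers, loss of the alkoxide, protonation) should remove the auxiliary oxygen from C5 without touching C6, C9 or C10; alcohol 6 is recovered.

Step 7
Reactants: 11 unsaturated bicyclic ketone
Product: 12 saturated bicyclic ketone
Conditions: H2 (1 atm), Pd/C, EtOAc, rt
Reagents that add atoms: none
Why: Heterogeneous hydrogenation of the strained trisubstituted alkene from the exo face (the endo face is screened by the three-carbon bridge) should place H7 syn to the bridge and the CH2CO2tBu arm endo.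

Step 8
Reactants: 12 saturated bicyclic ketone
Product: 13 α-hydroxy ketone (axial C5–OH)
Conditions: KN(SiMe3)2 (1.1 equiv), THF, −78 °C; then 2-(phenylsulfonyl)-3-phenyloxaziridine, −78 °C; aq. NH4Cl at −78 °C
Reagents that add atoms: 2-(phenylsulfonyl)-3-phenyloxaziridine (Davis oxaziridine), O=S(=O)(N1OC1c1ccccc1)c1ccccc1
Why: Kinetic deprotonation at the CH2 (C5) rather than the methyl-bearing C10, then enolate hydroxylation from the open exo face, should give the axial C5 hydroxyl syn to the bridge; the low temperature keeps the enolate from expelling the bridge oxygen.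

Step 9
Reactants: 13 α-hydroxy ketone
Product: 14 tertiary alcohol with CH2O-t-Bu on C1
Conditions: t-BuOCH2Li (4 equiv; from t-BuOMe, s-BuLi, KOtBu, then LiBr), THF, −78 → −40 °C; aq. NH4Cl
Reagents that add atoms: tert-butoxymethyllithium, [Li]COC(C)(C)C (made in the flask from tert-butyl methyl ether, COC(C)(C)C)
Why: 1,2-Addition of an α-alkoxy alkyllithium (hydroxymethyl anion equivalent) to the ketone; the endo face is closed by the two-carbon bridge and its endo side chain, so the reagent, held by the C5 lithium alkoxide on the same side, should enter exo and leave the C1 hydroxyl anti to the bridge.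

Step 10
Reactants: 14 tertiary alcohol
Product: 15 β-dimethylamino ester
Conditions: LiN(iPr)2 (3.5 equiv), THF, −78 °C; then Me2N=CH2+ I−, −78 → 0 °C
Reagents that add atoms: N,N-dimethylmethyleneiminium iodide (Eschenmoser's salt), C=[N+](C)C.[I-]
Why: Mannich aminomethylation of the tert-butyl ester enolate after both hydroxyls are converted to alkoxides; the new C11 centre forms as a mixture and disappears in step 11.

Step 11
Reactants: 15 β-dimethylamino ester
Product: 17 tert-butyl acrylate, via trimethylammonium iodide 16 (not isolated)
Conditions: MeI, MeOH, rt; then DBU, CH2Cl2, rt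
Reagents that add atoms: none
Why: N-Quaternisation followed by E1cB loss of trimethylamine should give the 2-substituted acrylate (C11=C13); no stereocenter.

Step 12
Reactants: 17 tert-butyl acrylate
Product: 18 C5 3-methylbutanoate
Conditions: (Me2CHCH2CO)2O, DMAP (0.2 equiv), Et3N, CH2Cl2, rt
Reagents that add atoms: 3-methylbutanoic anhydride, CC(C)CC(=O)OC(=O)CC(C)C
Why: DMAP-catalysed acylation of the only secondary hydroxyl (C5); the tertiary C1 hydroxyl is unreactive and, being trans-diaxial to the C5 oxygen on the rigid bicycle, cannot take over the acyl group.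

Step 13
Reactants: 18 C5 3-methylbutanoate
Product: 20 cis-fused α-methylene lactone triol monoester, via hydroxy acid 19 (not isolated)
Conditions: CF3CO2H–CH2Cl2 (1:3), 0 °C → rt; then TfOH (0.1 equiv), CH2Cl2, 0 °C → rt; aq. NaHCO3
Reagents that add atoms: none
Why: Proposed new method: after acidolysis of both tert-butyl groups, the bridging ether oxygen is protonated and the carbonyl oxygen of the endo acrylic acid arm on C7, which lies antiperiplanar to the C6–O bond, should displace it at C6 in a 5-exo-tet SN2 step (inversion at C6, the former bridge oxygen stays on C9 as the free hydroxyl, the cis-fused lactone forms); the C5 ester is gauche to the breaking bond and the C1 and C2 hydroxyls would need a four-membered ring or the wrong face, so they cannot compete; the closest known reactions are the acid-promoted acetolysis of oxygen bridges in oxabicyclic ethers and epoxide- or halonium-opening lactonisations.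

Step 14
Reactants: 20 lactone with C2 = CH2OH
Product: 21 α-hydroxy aldehyde
Conditions: TEMPO (0.1 equiv), PhI(OAc)2 (1.2 equiv), CH2Cl2, rt
Reagents that add atoms: none
Why: Oxoammonium oxidation, selective for the primary C2 hydroxyl over the secondary C9 and tertiary C1 hydroxyls, should stop at the aldehyde.

Step 15
Reactants: 21 α-hydroxy aldehyde
Product: 22 (Z)-allylic alcohol
Conditions: (Z)-1-bromopropene (3 equiv), CrCl2 (6 equiv), NiCl2 (1 mol %), DMF, rt
Reagents that add atoms: (Z)-1-bromoprop-1-ene, C/C=C\Br
Why: Nozaki–Hiyama–Kishi addition of the alkenylchromium reagent to the aldehyde should tolerate the free hydroxyls, the ester and the α-methylene lactone and keep the (Z)-geometry; the C2 carbinol forms as both epimers, which converge in step 16.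

Step 16
Reactants: 22 (Z)-allylic alcohol
Product: 23 target
Conditions: MnO2 (activated, excess), CH2Cl2, rt, dark
Reagents that add atoms: none
Why: Allylic oxidation with MnO2 should convert only the allylic C2 hydroxyl into the ketone, leave the C9 hydroxyl alone, and be mild enough to keep the (Z)-enone from isomerising.

**Compound list**
1 | 3-bromofuran | Brc1ccoc1 | starting material
2 | (2-tert-butoxy-2-oxoethyl)zinc bromide, BrZnCH2CO2tBu | CC(C)(C)OC(=O)C[Zn]Br | starting material
3 | tert-butyl 2-(furan-3-yl)acetate | CC(C)(C)OC(=O)Cc1ccoc1 | intermediate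
4 | 2,2-diethoxy-N,N-dimethylacetamide | CCOC(OCC)C(=O)N(C)C | starting material
5 | 1,1-diethoxybutan-2-one | CCC(=O)C(OCC)OCC | intermediate
6 | (R)-1-phenylethanol | C[C@@H](O)c1ccccc1 | starting material
7 | 1-ethoxy-1-[(1R)-1-phenylethoxy]butan-2-one (acetal carbon: both epimers) | CCC(=O)C(OCC)O[C@H](C)c1ccccc1 | intermediate
8 | (Z)-1-ethoxy-1-[(1R)-1-phenylethoxy]-2-(triethylsilyloxy)but-2-ene | C/C=C(\O[Si](CC)(CC)CC)C(OCC)O[C@H](C)c1ccccc1 | intermediate
9 | 1-[(1R)-1-phenylethoxy]-2-(triethylsilyloxy)but-2-enylium triflate (alkoxy-substituted oxyallyl cation) | C/C=C(\O[Si](CC)(CC)CC)C=[O+][C@H](C)c1ccccc1.[O-]S(=O)(=O)C(F)(F)F | intermediate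
10 | (4+3) adduct, 8-oxabicyclo[3.2.1]oct-6-en-3-one: C1 ketone, oxygen bridge C6–O–C9, C7=C8 with CH2CO2tBu on C7, (1R)-1-phenylethoxy on C5 and methyl on C10 both equatorial (anti) | O1[C@H]2C(CC(=O)OC(C)(C)C)=C[C@@H]1[C@H](C)C(=O)[C@@H]2O[C@H](C)c1ccccc1 | intermediate
11 | as 10 with C5 = CH2 (auxiliary oxygen removed) | O1[C@H]2C(CC(=O)OC(C)(C)C)=C[C@@H]1[C@H](C)C(=O)C2 | intermediate
12 | as 11 with C7–C8 saturated; CH2CO2tBu on C7 endo (anti), H7 syn | O1[C@H]2[C@H](CC(=O)OC(C)(C)C)C[C@@H]1[C@H](C)C(=O)C2 | intermediate
13 | as 12 with an axial hydroxyl on C5 (syn) | O1[C@H]2[C@H](CC(=O)OC(C)(C)C)C[C@@H]1[C@H](C)C(=O)[C@H]2O | intermediate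
14 | as 13 with C1 a tertiary carbinol: OH anti, CH2O-t-Bu (C2) syn | O1[C@H]2[C@H](CC(=O)OC(C)(C)C)C[C@@H]1[C@H](C)[C@@](O)(COC(C)(C)C)[C@H]2O | intermediate
15 | as 14 with CH(CH2NMe2)CO2tBu on C7 (C11: both epimers) | O1[C@H]2[C@H](C(CN(C)C)C(=O)OC(C)(C)C)C[C@@H]1[C@H](C)[C@@](O)(COC(C)(C)C)[C@H]2O | intermediate
16 | trimethylammonium iodide of 15 | O1[C@H]2[C@H](C(C[N+](C)(C)C)C(=O)OC(C)(C)C)C[C@@H]1[C@H](C)[C@@](O)(COC(C)(C)C)[C@H]2O.[I-] | intermediate
17 | as 14 with C(=CH2)CO2tBu on C7 (tert-butyl acrylate) | O1[C@H]2[C@H](C(=C)C(=O)OC(C)(C)C)C[C@@H]1[C@H](C)[C@@](O)(COC(C)(C)C)[C@H]2O | intermediate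
18 | C5 3-methylbutanoate of 17 | O1[C@H]2[C@H](C(=C)C(=O)OC(C)(C)C)C[C@@H]1[C@H](C)[C@@](O)(COC(C)(C)C)[C@H]2OC(=O)CC(C)C | intermediate
19 | as 18 with free acrylic acid on C7 and free CH2OH on C1, bridge intact | O1[C@H]2[C@H](C(=C)C(O)=O)C[C@@H]1[C@H](C)[C@@](O)(CO)[C@H]2OC(=O)CC(C)C | intermediate
20 | target skeleton with CH2OH in place of the enone: cis-fused α-methylene γ-lactone (C6–O inverted), free C9–OH and C1–OH, C5 3-methylbutanoate | C=C1C(=O)O[C@@H]2[C@H]1C[C@@H](O)[C@H](C)[C@@](O)(CO)[C@H]2OC(=O)CC(C)C | intermediate
21 | as 20 with CHO on C1 (α-hydroxy aldehyde) | C=C1C(=O)O[C@@H]2[C@H]1C[C@@H](O)[C@H](C)[C@@](O)(C=O)[C@H]2OC(=O)CC(C)C | intermediate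
22 | as 20 with CH(OH)–(Z)-CH=CH–CH3 on C1 (C2: both epimers) | C=C1C(=O)O[C@@H]2[C@H]1C[C@@H](O)[C@H](C)[C@@](O)(C(O)/C=C\C)[C@H]2OC(=O)CC(C)C | intermediate
23 | CNP0186412.2, (1S,5S,6R,7S,9R,10S) in the numbering used here | C=C1C(=O)O[C@@H]2[C@H]1C[C@@H](O)[C@H](C)[C@@](O)(C(=O)/C=C\C)[C@H]2OC(=O)CC(C)C | target

**Step count and risks**
Total steps: 16. Longest linear sequence: 15 (steps 2 to 16; step 1 is a one-step branch).

Steps most likely to fail:

1. Step 13. The bridging ether may resist displacement, the opening may reverse by re-closure of the bridge from the C9 hydroxyl, or the C5 ester may migrate under acid. Fallback with known chemistry, setting out from 18 and returning at 20: the inversion at C6 is moved to a Mitsunobu lactonisation. 18 is treated with Me2BBr (CH2Cl2, −78 → 0 °C), which should remove both tert-butyl groups and cleave the bridge by bromide attack at the less hindered C9 (inversion), leaving the C6 hydroxyl in the bromo hydroxy acid F1. PPh3 and DIAD (THF, high dilution) should close the γ-lactone at C6 with inversion, since the neopentyl C2 hydroxyl and the tertiary C1 hydroxyl cannot be displaced, giving the bromo lactone F2. HCO2Cs (18-crown-6, DMF) should displace the C9 bromide with a second inversion to give the C9 formate F3, and NaHCO3 in MeOH should release 20.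

2. Step 5. The two cation termini may pair with the wrong furan α-carbons, and the facial bias of the auxiliary may erode with the substituted partners. Fallback, setting out from 3 and the appropriate enantiomer of 1-phenylethanol (F8) and returning at 11: the alkoxy group is moved to the methyl-bearing terminus. Commercial 3,3-dimethoxybutan-2-one is transketalised with F8 (TsOH) to the mixed ketal F4 and silylated on its methyl ketone (Et3SiCl, LiN(iPr)2) to the enol ether F5. Ionisation with Me3SiOTf in the presence of 3 should then pair the unsubstituted CH2 terminus with the hindered furan α-carbon and the fully substituted terminus with the free one, so that sterics alone fix the orientation, giving the cycloadduct F6. SmI2 in THF–MeOH should remove the tertiary alkoxy group, and protonation from the exo face should set the equatorial C10 methyl of 11.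

3. Step 9. The basic reagent may enolise the ketone toward C10, with β-elimination of the bridge, instead of adding to the hindered carbonyl. Fallback, setting out from 13 and returning at 14: the small, less basic dimethylsulfonium methylide (Me3S+ I−, n-BuLi, THF, 0 °C; Corey–Chaykovsky reaction) should attack from the exo face and give the spiro-epoxide F7 with its oxygen anti to the bridge. KOtBu in t-BuOH (60 °C) should then open the epoxide at its CH2 carbon to give 14.

Further compounds
F1 | step 13 | bromo hydroxy acid: monocyclic cycloheptane with C9–Br (inverted), free C6–OH (retained), acrylic acid on C7, C1(OH)CH2OH, C5 3-methylbutanoate | C=C(C(=O)O)[C@@H]1C[C@H](Br)[C@H](C)[C@@](O)(CO)[C@@H](OC(=O)CC(C)C)[C@H]1O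
F2 | step 13 | bromo lactone: 20 with bromine in place of the C9 hydroxyl, opposite configuration at C9 | C=C1C(=O)O[C@@H]2[C@H]1C[C@H](Br)[C@H](C)[C@@](O)(CO)[C@H]2OC(=O)CC(C)C
F3 | step 13 | C9 formate of 20 | C=C1C(=O)O[C@@H]2[C@H]1C[C@@H](OC=O)[C@H](C)[C@@](O)(CO)[C@H]2OC(=O)CC(C)C
F4 | step 5 | 3-methoxy-3-(1-phenylethoxy)butan-2-one (ketal carbon: both epimers) | CC(=O)C(C)(OC)OC(C)c1ccccc1
F5 | step 5 | 3-methoxy-3-(1-phenylethoxy)-2-(triethylsilyloxy)but-1-ene | C=C(O[Si](CC)(CC)CC)C(C)(OC)OC(C)c1ccccc1
F6 | step 5 | cycloadduct as 11 with an additional 1-phenylethoxy group on C10 (C10 configuration open) | O1[C@H]2C(CC(=O)OC(C)(C)C)=C[C@@H]1C(C)(OC(C)c1ccccc1)C(=O)C2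
F7 | step 9 | spiro-epoxide at C1 of 13: epoxide oxygen anti, CH2 syn | O1[C@H]2[C@H](CC(=O)OC(C)(C)C)C[C@@H]1[C@H](C)[C@@]3(CO3)[C@H]2O
F8 | step 5 | 1-phenylethanol (one enantiomer; its centre is written without a stereodescriptor here and in F4–F6) | CC(O)c1ccccc1
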